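**Retrosynthetic overview**

1. Target 28 is a diosphenol (an enolised 1,2-diketone) in a 4-hydroxy-2H-pyran-3(6H)-one ring (O1, C2 stereocentre, C3 ketone, C4 enol carbon, C5, C6). The C4=C5 enol double bond is stored as a tertiary silyloxy group on C5 and released, with all protecting groups, by acid dehydration of ketol 27 (step 13).
2. The C3–C4 bond is cut as an acyloin bond: ether-linked dialdehyde 26 is closed by an NHC-catalysed intramolecular benzoin reaction (step 12), the only ring-forming event. The feature that allows it: ring C3 and C4 are both carbonyl-derived carbons, each carrying only one further carbon, so both can be formyl groups and one can be inverted in polarity.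
3. Dialdehyde 26 comes from bis-PMB ether 24. The O1–C6 ether bond and the C5 carbinol arise together when the alkoxide of 20 opens 2,2-disubstituted epoxide 16 (step 8); 1,3-dichloroacetone supplies ring C4, C5 and C6.
4. The (E)-enoate comes from carboalumination/iodination of alkyne 18, then palladium-catalysed alkoxycarbonylation with tert-butyl 6-hydroxyhexanoate; C2 comes from (S)-PMB glycidyl ether (chiral pool).
5. Side chain: (E)-crotylboration of acetaldehyde sets the anti methyl/hydroxyl pair; cross-metathesis sets the E-alkene.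

Key step: step 12

Remark 1: (S)-4-methoxybenzyl glycidyl ether 17 and tert-butyl 6-hydroxyhexanoate 23 are taken as catalogue compounds.
Remark 2: ring C5 is sp2 in the target, so it is carried as a mixture of epimers in 16 and 21–27. The target enol is expected to be base-labile (enol drift, C2 epimerisation), so no basic step follows ring closure.
Abbreviations: PMB = 4-methoxybenzyl, TBS = tert-butyldimethylsilyl, TES = triethylsilyl, Ipc = isopinocampheyl.

**Route**

Step 1
Reactants: 1 acetaldehyde; 2 (E)-but-2-ene; 3 (+)-B-methoxydiisopinocampheylborane (chiral boron reagent)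
Product: 7 (2S,3R)-3-methylpent-4-en-2-ol, via (E)-crotylpotassium 4 (not isolated), via B-[(E)-but-2-enyl]diisopinocampheylborane 5 (not isolated), via borinate ester 6 (not isolated)
Conditions: 2, KOt-Bu, n-BuLi, THF, −78 to −45 °C; 3, −78 °C; BF3·OEt2; 1, −78 °C; then NaOH, H2O2
Reagents that add atoms: none
Why: Brown asymmetric crotylboration through a closed chair (Zimmerman–Traxler) transition state, in which the E-crotyl geometry gives the anti methyl/hydroxyl pair and the Ipc groups derived from (−)-α-pinene select the aldehyde face that should give the (2S,3R) enantiomer.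

Step 2
Reactants: 7 (2S,3R)-3-methylpent-4-en-2-ol
Product: 8 TBS ether of 7
Conditions: TBSCl, imidazole, DMF, rt
Reagents that add atoms: tert-butyldimethylsilyl chloride, CC(C)(C)[Si](C)(C)Cl
Why: Standard silylation of a secondary alcohol, which protects the future side-chain hydroxyl against the alkoxide, oxidation and carbene steps and touches no stereocentre.

Step 3
Reactants: 9 1,3-dichloroacetone; 10 allylmagnesium bromide
Product: 11 1-chloro-2-(chloromethyl)pent-4-en-2-ol
Conditions: 10, Et2O, −78 °C; NH4Cl (aq) at −78 °C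
Reagents that add atoms: none
Why: Grignard addition to the ketone is faster than halide displacement at −78 °C and a cold quench keeps the bis(chloromethyl) carbinol from closing to the epoxide; the product is achiral.

Step 4
Reactants: 11 1-chloro-2-(chloromethyl)pent-4-en-2-ol; 12 4-methoxybenzyl alcohol
Product: 15 2-allyl-2-{[(4-methoxybenzyl)oxy]methyl}oxirane (racemic), via 2-allyl-2-(chloromethyl)oxirane 13 (not isolated), via sodium chlorohydrin alkoxide 14 (not isolated)
Conditions: NaH (3 equiv), 11 (2 equiv), 12 (1 equiv), THF–DMF, 0 °C to rt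
Reagents that add atoms: none
Why: Williamson-type glycidylation with an epichlorohydrin analogue: the alkoxide of 11 closes to 13, the benzylic alkoxide opens it at the unsubstituted CH2, and the tertiary alkoxide 14 closes onto the remaining CH2Cl; excess 13 suppresses double addition, and the new centre (future ring C5) needs no control.

Step 5
Reactants: 15 racemic allyl epoxide; 8 TBS ether
Product: 16 2-[(PMB-oxy)methyl]-2-[(2E,4R,5S)-5-(TBS-oxy)-4-methylhex-2-en-1-yl]oxirane (both epimers at the oxirane carbon)
Conditions: second-generation Hoveyda–Grubbs catalyst [RuCl2(H2IMes)(=CH–C6H4-2-Oi-Pr), C31H38Cl2N2ORu] (5 mol%), 15 (2.5 equiv), CH2Cl2, 40 °C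
Reagents that add atoms: none
Why: Olefin cross-metathesis between an unhindered terminal alkene (in excess) and an allylically branched alkene favours the cross product and, being reversible, the E-alkene; epoxide, ethers and stereocentres are not touched.

Step 6
Reactants: 17 (S)-4-methoxybenzyl glycidyl ether
Product: 18 (2S)-1-[(4-methoxybenzyl)oxy]pent-4-yn-2-ol
Conditions: lithium acetylide–ethylenediamine complex, DMSO, rt
Reagents that add atoms: lithium acetylide–ethylenediamine complex, [Li]C#C.NCCN
Why: SN2 opening of the terminal epoxide at its CH2 carbon by acetylide leaves the C–O bond of the stereocentre (future ring C2) intact, so the configuration is carried over from the chiral pool.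

Step 7
Reactants: 18 (2S)-1-[(4-methoxybenzyl)oxy]pent-4-yn-2-ol
Product: 20 (2S,4E)-5-iodo-1-[(4-methoxybenzyl)oxy]-4-methylpent-4-en-2-ol, via alkenylalane 19 (not isolated)
Conditions: Me3Al, Cp2ZrCl2 (0.3 equiv), CH2Cl2, 0 °C to rt; then I2, THF, −30 °C
Reagents that add atoms: trimethylaluminium, C[Al](C)C; iodine, II
Why: Negishi zirconium-catalysed carboalumination adds methyl and aluminium syn across the terminal alkyne with aluminium at the terminus, and iodinolysis with retention gives the E-trisubstituted vinyl iodide that fixes the enoate geometry; the hydroxyl is carried as its aluminium alkoxide.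

Step 8
Reactants: 20 vinyl iodide alcohol; 16 side-chain epoxide
Product: 22 TES ether of the coupled tertiary alcohol (2-C-substituted glycerol 1-alkyl 3-PMB 2-TES triether; both epimers at the carbinol carbon), via tertiary sodium alkoxide 21 (not isolated)
Conditions: NaH, 15-crown-5 (cat.), 20 (1.2 equiv), DMF, 0 °C; 16, 60 °C; then Et3SiCl, 0 °C to rt
Reagents that add atoms: chlorotriethylsilane, CC[Si](Cl)(CC)CC
Why: Base-mediated opening of a 2,2-disubstituted epoxide by an alkoxide occurs at the unsubstituted carbon, which forms the O1–C6 ether bond and the C5 tertiary alkoxide in one event; the alkoxide is silylated in the same flask, and the C2 stereocentre only acts as the nucleophilic oxygen carrier.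

Step 9
Reactants: 22 vinyl iodide; 23 tert-butyl 6-hydroxyhexanoate
Product: 24 (E)-enoate (iodine of 22 replaced by C(=O)O(CH2)5CO2t-Bu)
Conditions: PdCl2(PPh3)2 (5 mol%), CO (1 atm), 23 (3 equiv), Et3N, DMF, 60 °C
Reagents that add atoms: carbon monoxide, [C-]#[O+]
Why: Palladium-catalysed alkoxycarbonylation of a vinyl iodide (oxidative addition, CO insertion, alcoholysis of the acylpalladium) proceeds with retention of alkene geometry and tolerates silyl and PMB ethers.

Step 10
Reactants: 24 bis-PMB ether
Product: 25 primary diol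
Conditions: DDQ (2.6 equiv), CH2Cl2–pH 7 buffer, 0 °C
Reagents that add atoms: none
Why: Oxidative cleavage of both PMB ethers by DDQ under buffered conditions leaves silyl ethers, esters and the non-conjugated alkenes intact.

Step 11
Reactants: 25 diol
Product: 26 dialdehyde
Conditions: Dess–Martin periodinane (3 equiv), NaHCO3, CH2Cl2, 0 °C to rt; used crude
Reagents that add atoms: none
Why: Dess–Martin oxidation converts both primary alcohols to aldehydes without base strong enough to enolise the α-alkoxy aldehyde, so the C2 configuration should be kept; the tertiary and secondary oxygens are silyl-protected.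

Step 12
Reactants: 26 dialdehyde
Product: 27 ketol, tert-butyl 6-{[(2E)-4-{(2S)-4-hydroxy-3-oxo-5-(triethylsilyloxy)-5-[(2E,4R,5S)-5-(TBS-oxy)-4-methylhex-2-en-1-yl]tetrahydro-2H-pyran-2-yl}-3-methylbut-2-enoyl]oxy}hexanoate (mixture at C4 and C5)
Conditions: 2-(pentafluorophenyl)-6,7-dihydro-5H-pyrrolo[2,1-c][1,2,4]triazol-2-ium tetrafluoroborate (C11H7BF9N3, 20 mol%), i-Pr2NEt (20 mol%), CH2Cl2 (0.02 M), rt
Reagents that add atoms: none
Why: The triazolylidene adds to the less hindered formyl group on the C2 stereocentre, proton transfer gives the Breslow enaminol (an acyl anion equivalent), and this attacks the neopentyl, non-enolisable formyl group on the silyloxy-bearing carbon before the carbene is expelled, so two electrophilic acyl carbons are joined as the C3–C4 bond. The closest known reaction type is the NHC-catalysed intramolecular benzoin (acyloin) cyclisation of α-oxygenated aliphatic dialdehydes to six-membered α-ketols. The tetrahydropyranone ring closes in the 6-exo-trig mode, the attacked C=O being exocyclic to the forming ring. The new carbinol stereocentre at C4 is not controlled and need not be, because C4 and C5 both become sp2 in step 13, while the C2 stereocentre comes from 17 and meets only a catalytic amount of a weak amine base. The step needs cyclisation over oligomerisation, which high dilution and the six-membered ring should secure; it does not need a defined ketol regiochemistry, because 27 and its 4-keto-3-hydroxy isomer pass through the same C3/C4 enediol in step 13.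

Step 13
Reactants: 27 ketol
Product: 28 6,7-diketothiomarinolic acid C6
Conditions: TFA–H2O (9:1), CH2Cl2, 0 °C to rt; toluene co-evaporation; pH 7 buffer–MeOH
Reagents that add atoms: none
Why: Acidolysis removes the TES and TBS ethers and the tert-butyl ester, and the freed β-hydroxy ketone undergoes acid-catalysed aldol-type dehydration through the C3/C4 enediol with loss of the tertiary C5 hydroxyl, which can only place the double bond at C4=C5 and so should give the required enol tautomer without touching C2 or the side-chain stereocentres.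

**Compound list**

1 | acetaldehyde | CC=O | starting material
2 | (E)-but-2-ene | C/C=C/C | starting material
3 | (+)-B-methoxydiisopinocampheylborane | COB([C@H]1C[C@H]2C[C@@H]([C@@H]1C)C2(C)C)[C@H]1C[C@H]2C[C@@H]([C@@H]1C)C2(C)C | starting material
4 | (E)-crotylpotassium | C/C=C/C[K] | intermediate
5 | B-[(E)-but-2-enyl]diisopinocampheylborane | C/C=C/CB([C@H]1C[C@H]2C[C@@H]([C@@H]1C)C2(C)C)[C@H]1C[C@H]2C[C@@H]([C@@H]1C)C2(C)C | intermediate
6 | diisopinocampheylborinate ester of 7 | C=C[C@@H](C)[C@H](C)OB([C@H]1C[C@H]2C[C@@H]([C@@H]1C)C2(C)C)[C@H]1C[C@H]2C[C@@H]([C@@H]1C)C2(C)C | intermediate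
7 | (2S,3R)-3-methylpent-4-en-2-ol | C=C[C@@H](C)[C@H](C)O | intermediate
8 | tert-butyldimethyl{[(2S,3R)-3-methylpent-4-en-2-yl]oxy}silane | C=C[C@@H](C)[C@H](C)O[Si](C)(C)C(C)(C)C | intermediate
9 | 1,3-dichloroacetone | ClCC(=O)CCl | starting material
10 | allylmagnesium bromide | C=CC[Mg]Br | starting material
11 | 1-chloro-2-(chloromethyl)pent-4-en-2-ol | ClCC(O)(CCl)CC=C | intermediate
12 | 4-methoxybenzyl alcohol | COc1ccc(CO)cc1 | starting material
13 | 2-allyl-2-(chloromethyl)oxirane | ClCC1(CC=C)CO1 | intermediate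
14 | sodium 1-chloro-2-{[(4-methoxybenzyl)oxy]methyl}pent-4-en-2-olate | COc1ccc(COCC([O-])(CCl)CC=C)cc1.[Na+] | intermediate
15 | 2-allyl-2-{[(4-methoxybenzyl)oxy]methyl}oxirane (racemic) | COc1ccc(COCC2(CC=C)CO2)cc1 | intermediate
16 | 2-{[(4-methoxybenzyl)oxy]methyl}-2-[(2E,4R,5S)-5-(tert-butyldimethylsilyloxy)-4-methylhex-2-en-1-yl]oxirane (both epimers at the oxirane carbon) | COc1ccc(COCC2(C/C=C/[C@@H](C)[C@H](C)O[Si](C)(C)C(C)(C)C)CO2)cc1 | intermediate
17 | (S)-2-{[(4-methoxybenzyl)oxy]methyl}oxirane | COc1ccc(COC[C@@H]2CO2)cc1 | starting material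
18 | (2S)-1-[(4-methoxybenzyl)oxy]pent-4-yn-2-ol | C#CC[C@H](O)COCc1ccc(OC)cc1 | intermediate
19 | (E)-alkenyl(dimethyl)alane of 18, hydroxyl as dimethylaluminium alkoxide | C[Al](C)/C=C(\C)C[C@H](O[Al](C)C)COCc1ccc(OC)cc1 | intermediate
20 | (2S,4E)-5-iodo-1-[(4-methoxybenzyl)oxy]-4-methylpent-4-en-2-ol | I/C=C(\C)C[C@H](O)COCc1ccc(OC)cc1 | intermediate
21 | sodium alkoxide of 1-{[(2S,4E)-5-iodo-4-methyl-1-(PMB-oxy)pent-4-en-2-yl]oxy}-3-(PMB-oxy)-2-[(2E,4R,5S)-5-(TBS-oxy)-4-methylhex-2-en-1-yl]propan-2-ol | I/C=C(\C)C[C@H](OCC([O-])(COCc1ccc(OC)cc1)C/C=C/[C@@H](C)[C@H](C)O[Si](C)(C)C(C)(C)C)COCc1ccc(OC)cc1.[Na+] | intermediate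
22 | triethylsilyl ether of the tertiary alcohol of 21 | I/C=C(\C)C[C@H](OCC(O[Si](CC)(CC)CC)(COCc1ccc(OC)cc1)C/C=C/[C@@H](C)[C@H](C)O[Si](C)(C)C(C)(C)C)COCc1ccc(OC)cc1 | intermediate
23 | tert-butyl 6-hydroxyhexanoate | CC(C)(C)OC(=O)CCCCCO | starting material
24 | tert-butyl 6-{[(2E,5S)-3-methyl-6-(PMB-oxy)-5-{3-(PMB-oxy)-2-(triethylsilyloxy)-2-[(2E,4R,5S)-5-(TBS-oxy)-4-methylhex-2-en-1-yl]propoxy}hex-2-enoyl]oxy}hexanoate | CC(C)(C)OC(=O)CCCCCOC(=O)/C=C(\C)C[C@H](OCC(O[Si](CC)(CC)CC)(COCc1ccc(OC)cc1)C/C=C/[C@@H](C)[C@H](C)O[Si](C)(C)C(C)(C)C)COCc1ccc(OC)cc1 | intermediate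
25 | diol: as 24 with both PMB-oxy groups replaced by hydroxyl | CC(C)(C)OC(=O)CCCCCOC(=O)/C=C(\C)C[C@H](OCC(O[Si](CC)(CC)CC)(CO)C/C=C/[C@@H](C)[C@H](C)O[Si](C)(C)C(C)(C)C)CO | intermediate
26 | dialdehyde: as 25 with both CH2OH groups oxidised to CHO | CC(C)(C)OC(=O)CCCCCOC(=O)/C=C(\C)C[C@H](OCC(O[Si](CC)(CC)CC)(C=O)C/C=C/[C@@H](C)[C@H](C)O[Si](C)(C)C(C)(C)C)C=O | intermediate
27 | tert-butyl 6-{[(2E)-4-{(2S)-4-hydroxy-3-oxo-5-(triethylsilyloxy)-5-[(2E,4R,5S)-5-(TBS-oxy)-4-methylhex-2-en-1-yl]tetrahydro-2H-pyran-2-yl}-3-methylbut-2-enoyl]oxy}hexanoate (mixture at C4 and C5) | CC(C)(C)OC(=O)CCCCCOC(=O)/C=C(\C)C[C@@H]1OCC(O[Si](CC)(CC)CC)(C/C=C/[C@@H](C)[C@H](C)O[Si](C)(C)C(C)(C)C)C(O)C1=O | intermediate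
28 | 6-{[(2E)-4-{(2S)-4-hydroxy-5-[(2E,4R,5S)-5-hydroxy-4-methylhex-2-en-1-yl]-3-oxo-3,6-dihydro-2H-pyran-2-yl}-3-methylbut-2-enoyl]oxy}hexanoic acid (6,7-diketothiomarinolic acid C6) | C/C(=C\C(=O)OCCCCCC(=O)O)C[C@@H]1OCC(C/C=C/[C@@H](C)[C@H](C)O)=C(O)C1=O | target

**Step count and risks**

Total step count: 13. Longest linear sequence: 9 steps (1, 2, 5, 8, 9, 10, 11, 12, 13).

Steps most likely to fail:

Step 12. What may go wrong: loss of the C2 configuration by base-mediated enolisation of the α-alkoxy aldehyde or of the product ketone, intermolecular acyloin formation, or an amine-promoted intramolecular aldol. Fallback: setting out from 26, a base-free SmI2-mediated intramolecular pinacol coupling (SmI2, t-BuOH, THF, −78 °C), a reaction type known for α-alkoxy 1,6-dialdehydes, should form the same C3–C4 bond and give the 3,4-diol F1. This is converted with Bu2SnO into its dibutylstannylene acetal F2, and brief treatment with NBS should oxidise one carbinol to give ketol 27, possibly with the regioisomeric 4-keto-3-hydroxy ketol F3, which is an equally good substrate for step 13. The route is rejoined at 27.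

Step 13. What may go wrong: drift of the enol double bond towards C2, or loss of the C2 configuration, during the prolonged exposure to strong acid that the tert-butyl ester needs; incomplete dehydration is the lesser concern. Fallback: setting out from 27, the operation is split. Aqueous HF in MeCN at 0 °C should remove both silyl ethers and bring about the dehydration under mild acid to give the tert-butyl ester of the target F4. The ester is then cleaved without protic acid by TMSOTf and 2,6-lutidine (CH2Cl2, 0 °C), which should give the tris(trimethylsilyl) derivative F5 (silyl ester plus two silyl ethers); a pH 7 buffer–MeOH work-up releases 28.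

Step 8. What may go wrong: slow or incomplete opening of the hindered 2,2-disubstituted epoxide by the secondary alkoxide, with base-induced decomposition on long heating. Fallback: setting out from 20, the alkoxide is reacted with racemic 4-methoxybenzyl glycidyl ether (a far more reactive monosubstituted epoxide, used in excess) to give secondary alcohol F6. Dess–Martin oxidation gives 1,3-dialkoxyacetone F7, and allylmagnesium bromide 10 at −78 °C gives tertiary allyl carbinol F8. TESOTf with 2,6-lutidine gives its triethylsilyl ether F9, and cross-metathesis with 8 under the conditions of step 5 comes back to the route at 22.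

Further compounds
F1 | step 12 | 3,4-diol from pinacol coupling of 26 (C5-OTES, mixture of diastereomers) | CC(C)(C)OC(=O)CCCCCOC(=O)/C=C(\C)C[C@@H]1OCC(O[Si](CC)(CC)CC)(C/C=C/[C@@H](C)[C@H](C)O[Si](C)(C)C(C)(C)C)C(O)C1O
F2 | step 12 | dibutylstannylene acetal of F1 | CC(C)(C)OC(=O)CCCCCOC(=O)/C=C(\C)C[C@@H]1OCC(O[Si](CC)(CC)CC)(C/C=C/[C@@H](C)[C@H](C)O[Si](C)(C)C(C)(C)C)C2O[Sn](CCCC)(CCCC)OC12
F3 | step 12 | 4-keto-3-hydroxy regioisomer of 27 | CC(C)(C)OC(=O)CCCCCOC(=O)/C=C(\C)C[C@@H]1OCC(O[Si](CC)(CC)CC)(C/C=C/[C@@H](C)[C@H](C)O[Si](C)(C)C(C)(C)C)C(=O)C1O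
F4 | step 13 | tert-butyl ester of 28 | CC(C)(C)OC(=O)CCCCCOC(=O)/C=C(\C)C[C@@H]1OCC(C/C=C/[C@@H](C)[C@H](C)O)=C(O)C1=O
F5 | step 13 | trimethylsilyl ester bis(trimethylsilyl) ether of 28 | C[Si](C)(C)OC(=O)CCCCCOC(=O)/C=C(\C)C[C@@H]1OCC(C/C=C/[C@@H](C)[C@H](C)O[Si](C)(C)C)=C(O[Si](C)(C)C)C1=O
F6 | step 8 | 1-{[(2S,4E)-5-iodo-4-methyl-1-(PMB-oxy)pent-4-en-2-yl]oxy}-3-(PMB-oxy)propan-2-ol (both epimers at the carbinol) | I/C=C(\C)C[C@H](OCC(O)COCc1ccc(OC)cc1)COCc1ccc(OC)cc1
F7 | step 8 | 1-{[(2S,4E)-5-iodo-4-methyl-1-(PMB-oxy)pent-4-en-2-yl]oxy}-3-(PMB-oxy)propan-2-one | I/C=C(\C)C[C@H](OCC(=O)COCc1ccc(OC)cc1)COCc1ccc(OC)cc1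
F8 | step 8 | tertiary allyl carbinol from F7 (both epimers) | I/C=C(\C)C[C@H](OCC(O)(CC=C)COCc1ccc(OC)cc1)COCc1ccc(OC)cc1
F9 | step 8 | triethylsilyl ether of F8 | I/C=C(\C)C[C@H](OCC(O[Si](CC)(CC)CC)(CC=C)COCc1ccc(OC)cc1)COCc1ccc(OC)cc1
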